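The target's dihydrofuran ring (O1–C2–C3–C3a–C7a, catechol ring on C2) is read as ring C of a flavanone that has lost C4. The C3–C3a bond is disconnected as a 1,2-shift of ring A carbon C4a from C4 to C3. One oxidative operation with trivalent iodine contracts the pyranone of an (S)-flavanone to the trans-2-aryl-2,3-dihydrobenzofuran, relays C2 chirality to C3 and leaves old C4 as a C3 ester. That ester is later exchanged for the resorcinol ring by decarboxylative arylation. The precursor is (S)-6-bromo-2-(3,4-dimethoxyphenyl)chroman-4-one, whose bromide becomes the stilbene by Heck coupling.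

Key step: step 2

Assumption: the Pd(OCOCF3)2/t-BuPyOX catalyst is taken to show the same facial preference on chromones as on carbocyclic enones, so the (R)-ligand is specified for the (S)-flavanone; if the sense proves opposite, the (S)-ligand is used and nothing else changes.

Step 1
Reactants: 1 6-bromochromone; 2 3,4-dimethoxyphenylboronic acid
Product: 3 (S)-6-bromo-2-(3,4-dimethoxyphenyl)chroman-4-one
Conditions: Pd(OCOCF3)2 (5 mol%), (R)-t-BuPyOX [(R)-4-tert-butyl-2-(2-pyridyl)-4,5-dihydrooxazole] (6 mol%), NH4PF6 (30 mol%), H2O (5 equiv), ClCH2CH2Cl, 60 °C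
Reagents that add atoms: none
Why: Asymmetric conjugate addition of an arylboronic acid to a chromone under cationic divalent palladium/pyridine–oxazoline catalysis, in which the aryl–palladium species inserts the C2=C3 bond on the face left open by the ligand tert-butyl group (C2 set S by the ligand) and water protonates the palladium enolate; the cycle should not pass through zerovalent palladium, so the aryl bromide should survive.

Step 2
Reactants: 3 (S)-6-bromo-2-(3,4-dimethoxyphenyl)chroman-4-one
Product: 7 methyl (2S,3S)-5-bromo-2-(3,4-dimethoxyphenyl)-2,3-dihydrobenzofuran-3-carboxylate, via methyl enol ether 4 (not isolated), via C3 iodane 5 (not isolated), via orthoester 6 (not isolated)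
Conditions: PhI(OAc)2 (1.3 equiv), HC(OMe)3, conc. H2SO4 (1.5 equiv), 0 °C → rt; H2O quench, then NaHCO3
Reagents that add atoms: trimethyl orthoformate, COC(OC)OC; water, O
Why: Acid and HC(OMe)3 convert ketone 3 into methyl enol ether 4, which PhI(OAc)2 (trivalent iodine) attacks at C3 on the face opposite the C2 aryl while methanol adds to C4 to give ketal iodane 5; ring A carbon C4a then shifts from C4 to C3 antiperiplanar to the C3–I bond with loss of PhI, and the dimethoxycarbenium ion left at old C4 is trapped as orthoester 6, which the aqueous quench hydrolyses to ester 7. The closest known reaction type is the oxidative 1,2-aryl migration of aryl ketone ketals with trivalent iodine or Tl(NO3)3, which is established for the contraction of flavanones to trans-2-aryl-2,3-dihydrobenzofuran-3-carboxylates. The dihydrofuran ring is closed not by a cyclisation but by this semipinacol-type contraction of the six-membered pyranone, through a bridged phenonium-like transition state (formally 3-exo-tet at C3). The new stereocenter C3 is controlled by the existing C2 centre: anti iodination followed by inversion during the shift places the ester trans to the C2 aryl, which is also the thermodynamic epimer. The step needs migration of C4a in preference to a shift of the C2 aryl (isoflavone), dehydrogenation to the flavone and acid opening of the pyranone. The C4 ketal, whose oxygen lone pairs drive the C4→C3 shift, and fast enol-ether formation in HC(OMe)3, which removes the carbonyl needed for retro-oxa-Michael cleavage, should secure this.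

Step 3
Reactants: 7 methyl (2S,3S)-5-bromo-2-(3,4-dimethoxyphenyl)-2,3-dihydrobenzofuran-3-carboxylate; 8 3,5-dimethoxystyrene
Product: 9 methyl (2S,3S)-2-(3,4-dimethoxyphenyl)-5-[(E)-2-(3,5-dimethoxyphenyl)ethenyl]-2,3-dihydrobenzofuran-3-carboxylate
Conditions: Pd2(dba)3 (1.5 mol%), [HP(t-Bu)3]BF4 (6 mol%), Cy2NMe (1.2 equiv), dioxane, rt → 50 °C
Reagents that add atoms: none
Why: Mizoroki–Heck reaction of the aryl bromide with a styrene (oxidative addition to zerovalent palladium, syn insertion, syn β-hydride elimination) should give the E-stilbene, and the hindered tertiary amine at low temperature should not deprotonate C3, so the β-aryloxy ester should stay closed.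

Step 4
Reactants: 9 methyl (2S,3S)-2-(3,4-dimethoxyphenyl)-5-[(E)-2-(3,5-dimethoxyphenyl)ethenyl]-2,3-dihydrobenzofuran-3-carboxylate
Product: 11 (2S,3S)-2-(3,4-dimethoxyphenyl)-5-[(E)-2-(3,5-dimethoxyphenyl)ethenyl]-2,3-dihydrobenzofuran-3-carboxylic acid, via trimethylstannyl ester 10 (not isolated)
Conditions: Me3SnOH (5 equiv), ClCH2CH2Cl, 80 °C; then 1 M HCl wash
Reagents that add atoms: trimethyltin hydroxide, C[Sn](C)(C)O
Why: Tin hydroxide-mediated hydrolysis of a methyl ester runs under essentially neutral conditions, so no base strong enough to trigger E1cB cleavage of the C2–O1 bond is present and C2 should keep its configuration.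

Step 5
Reactants: 11 (2S,3S)-2-(3,4-dimethoxyphenyl)-5-[(E)-2-(3,5-dimethoxyphenyl)ethenyl]-2,3-dihydrobenzofuran-3-carboxylic acid
Product: 12 1,3-dioxoisoindolin-2-yl (2S,3S)-2-(3,4-dimethoxyphenyl)-5-[(E)-2-(3,5-dimethoxyphenyl)ethenyl]-2,3-dihydrobenzofuran-3-carboxylate
Conditions: N-hydroxyphthalimide (1.1 equiv), DIC (1.1 equiv), DMAP (0.1 equiv), CH2Cl2, 0 °C → rt
Reagents that add atoms: N-hydroxyphthalimide, O=C1c2ccccc2C(=O)N1O
Why: Carbodiimide (Steglich-type) esterification gives the redox-active ester, and low temperature with only catalytic DMAP should limit deprotonation at C3.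

Step 6
Reactants: 13 1-bromo-3,5-dimethoxybenzene
Product: 15 (3,5-dimethoxyphenyl)zinc chloride, via arylmagnesium bromide 14 (not isolated)
Conditions: Mg turnings, LiCl, THF, rt; then ZnCl2 (1.0 M in THF), 0 °C → rt; solution used directly
Reagents that add atoms: zinc dichloride, Cl[Zn]Cl
Why: Grignard formation by magnesium insertion into the aryl bromide followed by transmetallation to zinc is routine for electron-rich aryl bromides.

Step 7
Reactants: 12 1,3-dioxoisoindolin-2-yl (2S,3S)-2-(3,4-dimethoxyphenyl)-5-[(E)-2-(3,5-dimethoxyphenyl)ethenyl]-2,3-dihydrobenzofuran-3-carboxylate; 15 (3,5-dimethoxyphenyl)zinc chloride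
Product: 16 (2S,3S)-2-(3,4-dimethoxyphenyl)-3-(3,5-dimethoxyphenyl)-5-[(E)-2-(3,5-dimethoxyphenyl)ethenyl]-2,3-dihydrobenzofuran
Conditions: NiCl2·glyme (20 mol%), 4,4'-di-tert-butyl-2,2'-bipyridine (40 mol%), 15 (3 equiv), THF/DMF, rt; aq. HCl work-up
Reagents that add atoms: none
Why: Nickel-catalysed decarboxylative Negishi-type arylation of a redox-active ester, in which electron transfer from an aryl–nickel species of monovalent nickel fragments the phthalimide ester with loss of CO2 and the benzylic C3 radical is captured by nickel and reductively eliminated with the aryl group; the planar radical should be taken up on the face opposite the C2 aryl, so C3 is set S (trans) under control of the untouched C2 centre.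

Step 8
Reactants: 16 (2S,3S)-2-(3,4-dimethoxyphenyl)-3-(3,5-dimethoxyphenyl)-5-[(E)-2-(3,5-dimethoxyphenyl)ethenyl]-2,3-dihydrobenzofuran
Product: 17 (2S,3S)-2-(3,4-dihydroxyphenyl)-3-(3,5-dihydroxyphenyl)-5-[(E)-2-(3,5-dihydroxyphenyl)ethenyl]-2,3-dihydrobenzofuran (CNP0207985.1)
Conditions: BBr3 (12 equiv), CH2Cl2, −78 °C → 0 °C; ice-water quench
Reagents that add atoms: none
Why: Lewis acid-mediated cleavage of aryl methyl ethers (bromide attacks the methyl group of each boron-complexed ether) should free all six phenols without touching either stereocenter, and the low temperature is chosen to keep the C2–O1 bond and the E-stilbene intact.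

Compound list
1 | 6-bromochromone | O=c1ccoc2ccc(Br)cc12 | starting material
2 | 3,4-dimethoxyphenylboronic acid | COc1ccc(B(O)O)cc1OC | starting material
3 | (S)-6-bromo-2-(3,4-dimethoxyphenyl)chroman-4-one | Brc1ccc2c(c1)C(=O)C[C@@H](c1ccc(OC)c(OC)c1)O2 | intermediate
4 | (S)-6-bromo-2-(3,4-dimethoxyphenyl)-4-methoxy-2H-chromene | Brc1ccc2c(c1)C(OC)=C[C@@H](c1ccc(OC)c(OC)c1)O2 | intermediate
5 | (2R,3R)-3-[acetoxy(phenyl)-λ3-iodanyl]-6-bromo-2-(3,4-dimethoxyphenyl)-4,4-dimethoxychromane (iodine trans to the C2 aryl; C2 unchanged in space, descriptor altered by priority only) | Brc1ccc2c(c1)C(OC)(OC)[C@H](I(OC(C)=O)c1ccccc1)[C@@H](c1ccc(OC)c(OC)c1)O2 | intermediate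
6 | (2S,3S)-5-bromo-2-(3,4-dimethoxyphenyl)-3-(trimethoxymethyl)-2,3-dihydrobenzofuran | Brc1ccc2c(c1)[C@H](C(OC)(OC)OC)[C@@H](c1ccc(OC)c(OC)c1)O2 | intermediate
7 | methyl (2S,3S)-5-bromo-2-(3,4-dimethoxyphenyl)-2,3-dihydrobenzofuran-3-carboxylate (2,3-trans) | Brc1ccc2c(c1)[C@H](C(=O)OC)[C@@H](c1ccc(OC)c(OC)c1)O2 | intermediate
8 | 3,5-dimethoxystyrene | C=Cc1cc(OC)cc(OC)c1 | starting material
9 | methyl (2S,3S)-2-(3,4-dimethoxyphenyl)-5-[(E)-2-(3,5-dimethoxyphenyl)ethenyl]-2,3-dihydrobenzofuran-3-carboxylate | COc1cc(OC)cc(/C=C/c2ccc3c(c2)[C@H](C(=O)OC)[C@@H](c2ccc(OC)c(OC)c2)O3)c1 | intermediate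
10 | trimethylstannyl (2S,3S)-2-(3,4-dimethoxyphenyl)-5-[(E)-2-(3,5-dimethoxyphenyl)ethenyl]-2,3-dihydrobenzofuran-3-carboxylate | COc1cc(OC)cc(/C=C/c2ccc3c(c2)[C@H](C(=O)O[Sn](C)(C)C)[C@@H](c2ccc(OC)c(OC)c2)O3)c1 | intermediate
11 | (2S,3S)-2-(3,4-dimethoxyphenyl)-5-[(E)-2-(3,5-dimethoxyphenyl)ethenyl]-2,3-dihydrobenzofuran-3-carboxylic acid | COc1cc(OC)cc(/C=C/c2ccc3c(c2)[C@H](C(=O)O)[C@@H](c2ccc(OC)c(OC)c2)O3)c1 | intermediate
12 | 1,3-dioxoisoindolin-2-yl (2S,3S)-2-(3,4-dimethoxyphenyl)-5-[(E)-2-(3,5-dimethoxyphenyl)ethenyl]-2,3-dihydrobenzofuran-3-carboxylate | COc1cc(OC)cc(/C=C/c2ccc3c(c2)[C@H](C(=O)ON2C(=O)c4ccccc4C2=O)[C@@H](c2ccc(OC)c(OC)c2)O3)c1 | intermediate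
13 | 1-bromo-3,5-dimethoxybenzene | COc1cc(Br)cc(OC)c1 | starting material
14 | (3,5-dimethoxyphenyl)magnesium bromide | COc1cc([Mg]Br)cc(OC)c1 | intermediate
15 | (3,5-dimethoxyphenyl)zinc chloride | COc1cc([Zn]Cl)cc(OC)c1 | intermediate
16 | (2S,3S)-2-(3,4-dimethoxyphenyl)-3-(3,5-dimethoxyphenyl)-5-[(E)-2-(3,5-dimethoxyphenyl)ethenyl]-2,3-dihydrobenzofuran (2,3-trans) | COc1cc(OC)cc(/C=C/c2ccc3c(c2)[C@H](c2cc(OC)cc(OC)c2)[C@@H](c2ccc(OC)c(OC)c2)O3)c1 | intermediate
17 | (2S,3S)-2-(3,4-dihydroxyphenyl)-3-(3,5-dihydroxyphenyl)-5-[(E)-2-(3,5-dihydroxyphenyl)ethenyl]-2,3-dihydrobenzofuran (CNP0207985.1; 2,3-trans) | Oc1cc(O)cc(/C=C/c2ccc3c(c2)[C@H](c2cc(O)cc(O)c2)[C@@H](c2ccc(O)c(O)c2)O3)c1 | target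

Total step count: 8
Longest linear sequence: 7 (steps 1, 2, 3, 4, 5, 7, 8); step 6 is a one-step side branch.

Steps most likely to fail

Step 2. What may go wrong is competition with the C4a shift: migration of the electron-rich C2 aryl instead, dehydrogenation to the flavone, oxidation of the veratryl ring by the iodane, or acid-induced opening and reclosure of the pyranone with loss of C2 integrity. The fallback sets out from 3 and separates electrophilic activation from migration. PhNMe3Br3 in MeOH/HC(OMe)3 with catalytic TsOH should brominate enol ether 4 anti to the C2 aryl and give the α-bromo ketal (2R,3R)-3,6-dibromo-2-(3,4-dimethoxyphenyl)-4,4-dimethoxychromane F1. AgBF4 in MeOH then abstracts bromide and triggers the same C4→C3 shift of C4a, the known rearrangement of α-halo aryl ketals to 2-aryl esters. Aqueous work-up brings the route back at 7.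

Step 7. What may go wrong is slow capture of the stabilised benzylic C3 radical by nickel, which leads to dimerisation or reduction, attack of the basic organozinc on the activated ester with opening of the C2–O1 bond, and incomplete trans selectivity. The fallback sets out from 12 and dispenses with the preformed organometallic. A reductive cross-electrophile coupling with commercial 1-iodo-3,5-dimethoxybenzene (COc1cc(I)cc(OC)c1; NiBr2·glyme, 4,4'-di-tert-butyl-2,2'-bipyridine, Zn powder, DMA, rt) should generate the same C3 radical and the aryl–nickel partner in the flask. It comes back at 16 and makes no new compound (F0).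

Step 8. What may go wrong is Lewis-acid opening of the benzylic C2–O1 bond, cationic addition or oligomerisation at the stilbene, incomplete cleavage of six ethers, and air oxidation of the free catechol during isolation. The fallback sets out from 16 and uses a protecting-group relay. Iodide-assisted cleavage with BCl3/n-Bu4NI (CH2Cl2, −78 °C → 0 °C) is followed directly by peracetylation of the crude hexaphenol (Ac2O, pyridine). This should give (2S,3S)-2-(3,4-diacetoxyphenyl)-3-(3,5-diacetoxyphenyl)-5-[(E)-2-(3,5-diacetoxyphenyl)ethenyl]-2,3-dihydrobenzofuran F2, which can be purified on silica. Methanolysis with K2CO3/MeOH under argon then comes back at 17.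

Further compounds
F1 | step 2 | (2R,3R)-3,6-dibromo-2-(3,4-dimethoxyphenyl)-4,4-dimethoxychromane (bromine trans to the C2 aryl) | Brc1ccc2c(c1)C(OC)(OC)[C@H](Br)[C@@H](c1ccc(OC)c(OC)c1)O2
F0 | step 7 | none | none
F2 | step 8 | (2S,3S)-2-(3,4-diacetoxyphenyl)-3-(3,5-diacetoxyphenyl)-5-[(E)-2-(3,5-diacetoxyphenyl)ethenyl]-2,3-dihydrobenzofuran | CC(=O)Oc1cc(OC(C)=O)cc(/C=C/c2ccc3c(c2)[C@H](c2cc(OC(C)=O)cc(OC(C)=O)c2)[C@@H](c2ccc(OC(C)=O)c(OC(C)=O)c2)O3)c1
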